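**Plan**

Retrosynthetic cuts, last-formed first: the two aryl acetate O–acyl bonds; pyranone C4–C5 and O1–C2 (one operation); the two acyl C–Cl bonds; the bond from the bridging CH2 to the malonyl carbon; the C8–CHO bond; the chromene C4–C4a and O1–C2 bonds (propargyl ether Claisen cascade); the propargyl O–C bond; the aryl–acyl bond.
Enabling feature: pyranone O1, C6 (ethyl) and C5 (methyl) are the enol of symmetrical pentan-3-one, and C2, C3, C4 with the methylene on C3 are a 2-substituted malonyl unit, so the ring splits into two three-atom halves with no regiochemical choice.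
Forward order: benzene ring from phloroglucinol, acyl group, chromene ring, C8 formyl group, phenol acetates, malonyl unit, dichloride, then the pyranone ring last by C-acylation/O-acylation with the silyl enol ether, then removal of the acetates.
Stereochemistry: the target has no stereogenic centre; the centres of two transient intermediates are racemic and are erased by enolisation, and the enol ether geometry disappears in the pyranone.

Key step: step 10

Remark: the target is treated as the 4-hydroxy-2-pyranone tautomer drawn in its SMILES; the phenols are carried as acetates from step 5 on, because a free hydroxyl ortho to the malonyl side chain would lactonise to a coumarin.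

**Route**

Step 1
Reactants: 1 phloroglucinol (benzene-1,3,5-triol); 2 2-methylpropanoyl chloride
Product: 3 2-methyl-1-(2,4,6-trihydroxyphenyl)propan-1-one
Conditions: AlCl3 (4 equiv), PhNO2/CH2Cl2, 0 °C to 40 °C; then ice/aq. HCl
Reagents that add atoms: none
Why: Friedel–Crafts acylation of the threefold activated ring, which should stop at the monoketone because the aluminium-chelated acyl group deactivates the arene toward a second acylation.

Step 2
Reactants: 3 2-methyl-1-(2,4,6-trihydroxyphenyl)propan-1-one; 4 3-chloro-3-methylbut-1-yne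
Product: 5 1-{2,6-dihydroxy-4-[(2-methylbut-3-yn-2-yl)oxy]phenyl}-2-methylpropan-1-one
Conditions: CuCl2·2H2O (1 mol %), DBU (1.1 equiv), MeCN, 0 °C
Reagents that add atoms: none
Why: Copper-catalysed O-propargylation of a phenol with a tertiary propargylic chloride, in which one equivalent of DBU should ionise only the para hydroxyl, the most acidic one (vinylogous acid) and the one not tied up in a hydrogen bond to the ketone.

Step 3
Reactants: 5 1-{2,6-dihydroxy-4-[(2-methylbut-3-yn-2-yl)oxy]phenyl}-2-methylpropan-1-one
Product: 7 1-(5,7-dihydroxy-2,2-dimethyl-2H-chromen-6-yl)-2-methylpropan-1-one, via ortho-allenyl phenol 6 (not isolated)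
Conditions: o-xylene, 140 °C
Reagents that add atoms: none
Why: Aromatic propargyl Claisen rearrangement ([3,3]) to either of the two equivalent ortho carbons gives 6, whose 1,5-hydrogen shift and oxa-6π electrocyclisation should run through the former ether oxygen because the neighbouring hydroxyl is held in the chelate with the ketone, as is known for chelated 2,4-dihydroxyaryl ketone propargyl ethers.

Step 4
Reactants: 7 1-(5,7-dihydroxy-2,2-dimethyl-2H-chromen-6-yl)-2-methylpropan-1-one
Product: 8 5,7-dihydroxy-2,2-dimethyl-6-(2-methylpropanoyl)-2H-chromene-8-carbaldehyde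
Conditions: POCl3, DMF, EtOAc, 0 °C to rt; then H2O, 50 °C
Reagents that add atoms: N,N-dimethylformamide, CN(C)C=O (formyl carbon); water, O (formyl oxygen)
Why: Vilsmeier–Haack formylation at C8, the only unsubstituted ring carbon and one placed ortho/para to three oxygen donors, as is usual for acylphloroglucinols.

Step 5
Reactants: 8 5,7-dihydroxy-2,2-dimethyl-6-(2-methylpropanoyl)-2H-chromene-8-carbaldehyde
Product: 9 8-formyl-2,2-dimethyl-6-(2-methylpropanoyl)-2H-chromene-5,7-diyl diacetate
Conditions: Ac2O, Et3N, DMAP (cat.), CH2Cl2, 0 °C to rt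
Reagents that add atoms: acetic anhydride, CC(=O)OC(C)=O
Why: DMAP-catalysed O-acetylation of both phenols, needed because a free hydroxyl ortho to the future malonyl unit would lactonise to a coumarin and would later be acylated by the acid chloride.

Step 6
Reactants: 9 8-formyl-2,2-dimethyl-6-(2-methylpropanoyl)-2H-chromene-5,7-diyl diacetate; 10 Meldrum's acid (2,2-dimethyl-1,3-dioxane-4,6-dione)
Product: 12 8-[(2,2-dimethyl-4,6-dioxo-1,3-dioxan-5-yl)methyl]-2,2-dimethyl-6-(2-methylpropanoyl)-2H-chromene-5,7-diyl diacetate, via arylidene Meldrum's acid 11 (not isolated)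
Conditions: Hantzsch ester (diethyl 2,6-dimethyl-1,4-dihydropyridine-3,5-dicarboxylate, 1.1 equiv), L-proline (20 mol %), CH2Cl2, rt
Reagents that add atoms: none
Why: Knoevenagel condensation of the aldehyde with Meldrum's acid to 11 and conjugate hydride transfer from the Hantzsch ester (organocatalytic three-component reductive alkylation), under near-neutral conditions that should leave the aryl acetates, the ketone and the chromene alkene untouched.

Step 7
Reactants: 12 8-[(2,2-dimethyl-4,6-dioxo-1,3-dioxan-5-yl)methyl]-2,2-dimethyl-6-(2-methylpropanoyl)-2H-chromene-5,7-diyl diacetate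
Product: 14 2-{[5,7-diacetoxy-2,2-dimethyl-6-(2-methylpropanoyl)-2H-chromen-8-yl]methyl}propanedioic acid, via mono-tert-butyl malonate 13 (not isolated)
Conditions: t-BuOH/PhMe (1:1), 85 °C; evaporate; then CF3CO2H/CH2Cl2 (1:4), 0 °C to rt
Reagents that add atoms: tert-butanol, CC(C)(C)O (its oxygen remains as a carboxyl oxygen of 14)
Why: Nucleophilic ring opening of the 5-monosubstituted Meldrum's acid by the alcohol with loss of acetone, then acidolysis of the tert-butyl ester by alkyl–oxygen cleavage, a base-free unmasking of the malonic acid that the aryl acetates should survive.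

Step 8
Reactants: 14 2-{[5,7-diacetoxy-2,2-dimethyl-6-(2-methylpropanoyl)-2H-chromen-8-yl]methyl}propanedioic acid
Product: 15 2-{[5,7-diacetoxy-2,2-dimethyl-6-(2-methylpropanoyl)-2H-chromen-8-yl]methyl}propanedioyl dichloride
Conditions: (COCl)2 (2.5 equiv), DMF (cat.), CH2Cl2, 0 °C to rt; evaporate, use crude
Reagents that add atoms: oxalyl chloride, ClC(=O)C(Cl)=O
Why: Acid chloride formation by catalytic chloroiminium activation of each carboxyl group, with only gaseous by-products so that the moisture-sensitive dichloride needs no purification.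

Step 9
Reactants: 16 pentan-3-one
Product: 17 (Z)-trimethyl(pent-2-en-3-yloxy)silane
Conditions: Me3SiOTf, Et3N, Et2O, 0 °C to rt; pentane extraction, distillation
Reagents that add atoms: trimethylsilyl trifluoromethanesulfonate, C[Si](C)(C)OS(=O)(=O)C(F)(F)F
Why: Soft enolisation and O-silylation of the ketone with a silyl triflate and an amine base, which should give mainly the Z enol ether, whose geometry is without consequence for the next step.

Step 10
Reactants: 15 2-{[5,7-diacetoxy-2,2-dimethyl-6-(2-methylpropanoyl)-2H-chromen-8-yl]methyl}propanedioyl dichloride; 17 (Z)-trimethyl(pent-2-en-3-yloxy)silane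
Product: 19 8-[(6-ethyl-4-hydroxy-5-methyl-2-oxo-2H-pyran-3-yl)methyl]-2,2-dimethyl-6-(2-methylpropanoyl)-2H-chromene-5,7-diyl diacetate, via 3,5-dioxoacyl chloride 18 (not isolated)
Conditions: Et2O, −78 °C, slow addition of 17 (1.05 equiv) to 15; then −78 °C to rt
Reagents that add atoms: none
Why: The nucleophilic carbon of enol ether 17 attacks one acyl chloride of 15 (or the chlorocarbonyl ketene that 15 forms by loss of HCl), and loss of chlorotrimethylsilane leaves the 3,5-dioxoacyl chloride 18 (pyranone C4–C5 made). The diketone of 18 enolises across its central CH, which places the oxygen of the former pentanone carbonyl six atoms from the remaining acyl chloride, and a 6-exo-trig addition–elimination closes the lactone (O1–C2) before tautomerisation to the aromatic 4-hydroxy-2-pyranone. The closest known reaction type is the condensation of trimethylsilyl enol ethers with malonyl dichloride and its 2-alkyl homologues to 4-hydroxypyran-2-ones, applied here to a more functionalised dichloride. No stereocentre is formed, since the centres of 18 are lost on enolisation and the enol ether geometry goes with them. The step needs one enol ether per dichloride and ring closure through oxygen rather than carbon; slow addition of 17 to 15 at −78 °C keeps the dichloride in excess, and enolisation toward the central carbon rather than toward the ethyl CH2 makes the oxygen the internal nucleophile. Regiochemistry cannot go wrong because pentan-3-one is symmetrical, and the acetates keep the phenols from being acylated.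

Step 11
Reactants: 19 8-[(6-ethyl-4-hydroxy-5-methyl-2-oxo-2H-pyran-3-yl)methyl]-2,2-dimethyl-6-(2-methylpropanoyl)-2H-chromene-5,7-diyl diacetate
Product: 20 6-ethyl-4-hydroxy-3-{[5,7-dihydroxy-2,2-dimethyl-6-(2-methylpropanoyl)-2H-chromen-8-yl]methyl}-5-methyl-2H-pyran-2-one (CNP0266853.0)
Conditions: K2CO3 (3 equiv), MeOH, 0 °C to rt; then aq. HCl to pH 3
Reagents that add atoms: none
Why: Base-mediated methanolysis (transesterification) of the two aryl acetates, in which the pyranone is held as its unreactive enolate until acidification.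

**Compound list**

1 | phloroglucinol | Oc1cc(O)cc(O)c1 | starting material
2 | 2-methylpropanoyl chloride | CC(C)C(Cl)=O | starting material
3 | 2-methyl-1-(2,4,6-trihydroxyphenyl)propan-1-one | CC(C)C(=O)c1c(O)cc(O)cc1O | intermediate
4 | 3-chloro-3-methylbut-1-yne | CC(C)(Cl)C#C | starting material
5 | 1-{2,6-dihydroxy-4-[(2-methylbut-3-yn-2-yl)oxy]phenyl}-2-methylpropan-1-one | CC(C)C(=O)c1c(O)cc(OC(C)(C)C#C)cc1O | intermediate
6 | 2-methyl-1-[2,4,6-trihydroxy-3-(3-methylbuta-1,2-dien-1-yl)phenyl]propan-1-one (ortho-allenyl phenol, not isolated) | CC(C)C(=O)c1c(O)cc(O)c(C=C=C(C)C)c1O | intermediate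
7 | 1-(5,7-dihydroxy-2,2-dimethyl-2H-chromen-6-yl)-2-methylpropan-1-one | CC(C)C(=O)c1c(O)cc2OC(C)(C)C=Cc2c1O | intermediate
8 | 5,7-dihydroxy-2,2-dimethyl-6-(2-methylpropanoyl)-2H-chromene-8-carbaldehyde | CC(C)C(=O)c1c(O)c(C=O)c2OC(C)(C)C=Cc2c1O | intermediate
9 | 8-formyl-2,2-dimethyl-6-(2-methylpropanoyl)-2H-chromene-5,7-diyl diacetate | CC(C)C(=O)c1c(OC(C)=O)c(C=O)c2OC(C)(C)C=Cc2c1OC(C)=O | intermediate
10 | Meldrum's acid (2,2-dimethyl-1,3-dioxane-4,6-dione) | CC1(C)OC(=O)CC(=O)O1 | starting material
11 | 8-[(2,2-dimethyl-4,6-dioxo-1,3-dioxan-5-ylidene)methyl]-2,2-dimethyl-6-(2-methylpropanoyl)-2H-chromene-5,7-diyl diacetate (not isolated) | CC(C)C(=O)c1c(OC(C)=O)c(C=C3C(=O)OC(C)(C)OC3=O)c2OC(C)(C)C=Cc2c1OC(C)=O | intermediate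
12 | 8-[(2,2-dimethyl-4,6-dioxo-1,3-dioxan-5-yl)methyl]-2,2-dimethyl-6-(2-methylpropanoyl)-2H-chromene-5,7-diyl diacetate | CC(C)C(=O)c1c(OC(C)=O)c(CC3C(=O)OC(C)(C)OC3=O)c2OC(C)(C)C=Cc2c1OC(C)=O | intermediate
13 | 3-tert-butoxy-2-{[5,7-diacetoxy-2,2-dimethyl-6-(2-methylpropanoyl)-2H-chromen-8-yl]methyl}-3-oxopropanoic acid (racemic, not isolated) | CC(C)C(=O)c1c(OC(C)=O)c(CC(C(=O)O)C(=O)OC(C)(C)C)c2OC(C)(C)C=Cc2c1OC(C)=O | intermediate
14 | 2-{[5,7-diacetoxy-2,2-dimethyl-6-(2-methylpropanoyl)-2H-chromen-8-yl]methyl}propanedioic acid | CC(C)C(=O)c1c(OC(C)=O)c(CC(C(=O)O)C(=O)O)c2OC(C)(C)C=Cc2c1OC(C)=O | intermediate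
15 | 2-{[5,7-diacetoxy-2,2-dimethyl-6-(2-methylpropanoyl)-2H-chromen-8-yl]methyl}propanedioyl dichloride | CC(C)C(=O)c1c(OC(C)=O)c(CC(C(Cl)=O)C(Cl)=O)c2OC(C)(C)C=Cc2c1OC(C)=O | intermediate
16 | pentan-3-one | CCC(=O)CC | starting material
17 | (Z)-trimethyl(pent-2-en-3-yloxy)silane | C/C=C(\O[Si](C)(C)C)CC | intermediate
18 | 2-{[5,7-diacetoxy-2,2-dimethyl-6-(2-methylpropanoyl)-2H-chromen-8-yl]methyl}-4-methyl-3,5-dioxoheptanoyl chloride (diastereomer mixture, not isolated) | CCC(=O)C(C)C(=O)C(Cc1c(OC(C)=O)c(C(=O)C(C)C)c(OC(C)=O)c2C=CC(C)(C)Oc12)C(Cl)=O | intermediate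
19 | 8-[(6-ethyl-4-hydroxy-5-methyl-2-oxo-2H-pyran-3-yl)methyl]-2,2-dimethyl-6-(2-methylpropanoyl)-2H-chromene-5,7-diyl diacetate | CCc1oc(=O)c(Cc2c(OC(C)=O)c(C(=O)C(C)C)c(OC(C)=O)c3c2OC(C)(C)C=C3)c(O)c1C | intermediate
20 | 6-ethyl-4-hydroxy-3-{[5,7-dihydroxy-2,2-dimethyl-6-(2-methylpropanoyl)-2H-chromen-8-yl]methyl}-5-methyl-2H-pyran-2-one | CCc1oc(=O)c(Cc2c(O)c(C(=O)C(C)C)c(O)c3c2OC(C)(C)C=C3)c(O)c1C | target

**Step count**

Total: 11 steps. Longest linear sequence: 10 steps (steps 1 to 8, 10 and 11, from phloroglucinol); step 9 is a one-step side branch.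

**Steps most likely to fail**

Step 10. What may go wrong: loss of HCl from the dichloride to a ketene that oligomerises, acylation of a second enol ether molecule, or acid-induced addition to the chromene double bond, each outrunning the wanted C-acylation and ring closure. Fallback, setting out from aldehyde 9 and enol ether 17 and coming back at 19: 17 would be combined with malonyl dichloride (ClC(=O)CC(Cl)=O) in Et2O at −78 °C, the parent case of the same annulation, to give 6-ethyl-4-hydroxy-5-methyl-2H-pyran-2-one F1. F1, aldehyde 9 and the Hantzsch ester with L-proline in CH2Cl2 would then undergo Knoevenagel condensation at pyranone C3 to 8-[(6-ethyl-5-methyl-2,4-dioxo-2H-pyran-3(4H)-ylidene)methyl]-2,2-dimethyl-6-(2-methylpropanoyl)-2H-chromene-5,7-diyl diacetate F2 (not isolated), and conjugate hydride transfer to F2 would give 19. The methylene bridge is then made after the pyranone ring instead of before it.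

Step 3. What may go wrong: delivery of the hydrogen from the ortho hydroxyl next to the allene instead of from the former ether oxygen, so that the electrocyclisation closes in the wrong direction and the acyl group ends up at C8. Fallback, setting out from 5 and coming back at 7: 5 would be acetylated on both ortho hydroxyls (Ac2O, Et3N, DMAP, CH2Cl2) to 2-(2-methylpropanoyl)-5-[(2-methylbut-3-yn-2-yl)oxy]-1,3-phenylene diacetate F3. The Claisen cascade (o-xylene, 140 °C) would then pass through 5-hydroxy-4-(3-methylbuta-1,2-dien-1-yl)-2-(2-methylpropanoyl)-1,3-phenylene diacetate F4, whose only free hydroxyl is the former ether oxygen, to 2,2-dimethyl-6-(2-methylpropanoyl)-2H-chromene-5,7-diyl diacetate F5. Methanolysis of F5 (K2CO3, MeOH) would give 7 with the ring-closure direction fixed by the blocking groups.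

Step 2. What may go wrong: alkylation at an ortho hydroxyl or at a ring carbon, or double alkylation, instead of clean mono-O-alkylation at the para oxygen. Fallback, setting out from 3 and coming back at 7: 3 would be condensed with 3-methylbut-2-enal (CC(C)=CC=O) under ethylenediammonium diacetate catalysis in toluene at 80 °C (Knoevenagel condensation at a ring carbon, then oxa-6π electrocyclisation of the quinone methide), which gives chromene 7 directly and avoids the propargyl ether. Closure through the ortho oxygen is then also open and would give 1-(5,7-dihydroxy-2,2-dimethyl-2H-chromen-8-yl)-2-methylpropan-1-one F6, to be removed by chromatography.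

**Further compounds**

F1 | step 10 | 6-ethyl-4-hydroxy-5-methyl-2H-pyran-2-one | CCc1oc(=O)cc(O)c1C
F2 | step 10 | 8-[(6-ethyl-5-methyl-2,4-dioxo-2H-pyran-3(4H)-ylidene)methyl]-2,2-dimethyl-6-(2-methylpropanoyl)-2H-chromene-5,7-diyl diacetate (alkene geometry not defined, transient) | CCC1=C(C)C(=O)C(=Cc2c(OC(C)=O)c(C(=O)C(C)C)c(OC(C)=O)c3c2OC(C)(C)C=C3)C(=O)O1
F3 | step 3 | 2-(2-methylpropanoyl)-5-[(2-methylbut-3-yn-2-yl)oxy]-1,3-phenylene diacetate | CC(C)C(=O)c1c(OC(C)=O)cc(OC(C)(C)C#C)cc1OC(C)=O
F4 | step 3 | 5-hydroxy-4-(3-methylbuta-1,2-dien-1-yl)-2-(2-methylpropanoyl)-1,3-phenylene diacetate | CC(C)C(=O)c1c(OC(C)=O)cc(O)c(C=C=C(C)C)c1OC(C)=O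
F5 | step 3 | 2,2-dimethyl-6-(2-methylpropanoyl)-2H-chromene-5,7-diyl diacetate | CC(C)C(=O)c1c(OC(C)=O)cc2OC(C)(C)C=Cc2c1OC(C)=O
F6 | step 2 | 1-(5,7-dihydroxy-2,2-dimethyl-2H-chromen-8-yl)-2-methylpropan-1-one | CC(C)C(=O)c1c(O)cc(O)c2C=CC(C)(C)Oc12
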